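## The problem

Compound 13 is the branched profisetinidin triflavanoid fisetinidol-(4α→8)-[fisetinidol-(4α→6)]-catechin. Its core is a (2R,3S)-catechin (aromatic ring D, pyran ring F, catechol ring E) whose only two free positions on ring D, C8 and C6, are each bonded to C4 of a (2R,3S,4S)-fisetinidol unit (resorcinol ring A, pyran ring C, catechol ring B on C8; rings G, I and H in the same roles on C6). Ring D is therefore hexasubstituted and each C(sp3)–C(sp2) interflavanyl bond lies between two ortho oxygens, so two crowded bonds must be made on one ring, exactly twice and no more. The eight stereocentres fall into three islands (C2/C3 of ring F, C2/C3/C4 of ring C, C2/C3/C4 of ring I). Inside an island a centre can direct its neighbour, but the flat ring D insulates the islands from each other, so each needs its own source of absolute configuration. Rings A and G lack the 5-oxygen of catechin, so a C4 cation of this series is harder to form than in the procyanidins, and its only facial bias is the equatorial O3 next to it. The free compound has ten phenolic and three secondary hydroxyls, is oxidised by air, opens its pyran rings under base through quinone methides (epimerisation at C2, migration of a pyran ring to an oxygen of ring D), and can lose or scramble its interflavanyl bonds in strong acid, so the phenols must stay masked and be released under neutral conditions. The plan rests on one feature: rings C and I are identical, and in each the array O1–C2(H)(aryl)–C3(H)(OH)–C4(H)(ring D) is all-trans, with hydrogen on C2 and C4 and the only oxygen substituent on C3, β to O1. Such a ring is a 2,4-diaryl-1-benzopyrylium (flavylium) ring that has taken up hydride at C4 and then H and OH, syn, across the enol ether C2=C3 on the face away from ring D. Both upper heterocycles can therefore be attached to ring D as flat, achiral, aromatic rings and receive their six stereocentres afterwards, both at once.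

## Retrosynthesis

**13 ⇒ 12.**
- Bonds cut: the eleven O–CH2Ph bonds (ten phenolic, one on O3 of ring F).
- Why this cut: esters would need base, which opens the pyran rings of 13. Methyl ethers would need a strong Lewis acid at the most fragile stage.
- Gain: 12 has the same skeleton but tolerates organolithiums, mild acid, borane and alkaline peroxide, so it sets the protecting scheme for the whole route.
- Asked of the forward step: cleave the O-benzyl bonds and leave the ring C2–O1 bonds and the C4 diarylmethine bonds alone.

**12 ⇒ 10 (through 11).**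
- Bonds cut: C3–O and C2–H in rings C and I, four bonds and four stereocentres in all.
- Why this cut: the 3-hydroxyl sits where an enol ether C2=C3 directs boron. Syn addition puts H2 and O3 cis (so 2-aryl and 3-OH are trans). Attack anti to the C4 substituent makes 3,4-trans. The all-trans triad is thus the natural outcome of hydroboration–oxidation of a 4-aryl-4H-chromene.
- Neighbouring cut: C3–O and C4–H from a 2H-chromene gives the same relative result but makes C2 the controlling centre. It is kept in reserve.
- Gain: 10 has four stereocentres instead of eight.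
- Asked of the forward step: boron to C3, approach from the face opposite ring D, and survival of the β-aryloxyborane 11 until it is oxidised.

**10 ⇒ 9 ⇒ 8 (key disconnection).**
- Bonds cut: the two C4–H bonds, as hydride.
- Why this cut: what remains is the bis(flavylium) dication 9, with no stereocentre in rings C and I. It is reached by ionising the stereorandom bis(tertiary carbinol) 8.
- Against the classical cut: C4 is made stereogenic by forming a C–H bond rather than the crowded C–C bond. The C–C bond formation then carries no stereochemical burden, and the face is chosen by a chiral counter-anion that serves both arms.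
- Gain: of the eight stereocentres of 13 only the two of ring F are defined in 8.
- Asked of the forward step: hydride to C4 and not to C2, and catalyst-controlled choice of the same face on both arms.

**8 ⇒ 7 + 2 × 6.**
- Bonds cut: C4(ring C)–C8(ring D) and C4(ring I)–C6(ring D), at the carbonyl oxidation level, giving the 6,8-dianion 7 and two molecules of the flat flavone 6.
- Why this cut: 6 has no α-hydrogen, no stereocentre and no nucleophilic site, so it cannot enolise, epimerise or oligomerise. The number of unions is fixed at two by the two C–Li bonds. The C6/C8 regiochemical question disappears because both positions receive the same piece.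
- Gain: 45 skeletal carbons are divided 15 + 15 + 15.
- Asked of the forward step: clean double bromine–lithium exchange and 1,2-addition.

**7 ⇒ 4 ⇒ 3 ⇒ 2 ⇒ 1, and 6 ⇒ 5.**
- Bonds cut: two C–Br bonds and the benzyl ethers.
- Why this cut: ring D of 3 is the only trioxygenated ring and C6 and C8 are its only free positions, so bromination needs no directing device.
- Gain: 1 supplies C2 and C3 of ring F from the chiral pool, and 5 supplies rings A, B and the carbon skeleton of ring C (likewise G, H, I) ready-made.

## Roads not taken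

**Alternative 1: (the obvious, biomimetic cut).**
- Cut: both interflavanyl bonds, heterolytically, into a C4 benzylic cation and the nucleophilic ring D of 1.
- Forward key step: acid-promoted double Friedel–Crafts alkylation of 1 by two equivalents of the 2,3-trans-3,4-trans flavan-3,4-diol (+)-mollisacacidin A1, or a protected and C4-activated form of it.
- Why the chosen plan is better:
  - A1 carries three stereocentres, is not a stock chemical, and would need its own asymmetric synthesis before the union.
  - C4 becomes stereogenic in the crowded C–C bond-forming event on a planar cation biased only by the equatorial O3, and this happens at two sites.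
  - The 5-deoxy cation needs forcing activation, under which rings A and G of product and electrophile compete as nucleophiles.
  - The first substitution can occur at C8 or C6, with different follow-up rates.
  - In the chosen plan the C–C union has no stereochemical content, the electrophile cannot self-condense, and all upper stereocentres come from one catalyst and one relay.

**Alternative 2:**
- Cut: the same two bonds at the ketone level, but with C2 and C3 already in place.
- Forward key step: 7 is added to two equivalents of (2R,3R)-tetra-O-benzylfustin A2 to give the bis(tertiary carbinol) A3, whose hydroxyls are removed by ionic reduction (silane and acid).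
- Why the chosen plan is better:
  - A nucleophile prefers the C4 cation face anti to O3. Here the nucleophile is hydride, so ring D is pushed to the face of O3. This is the 3,4-cis (4β) series and not 12.
  - A2 needs an enantiopure dihydroflavonol.
  - The C3–H of A2 is acidic and β to the ring aryloxide, so the hindered base 7 can trigger ring opening.
  - The chosen plan uses the same carbanion on a ketone without α-hydrogen. It also reverses the order of events: hydrogen goes to C4 first and oxygen enters C3 afterwards, anti to ring D, as trans demands.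

**Alternative 3:**
- Cut: C4–C4a (to rings A and G) and O1–C2, so that the upper units grow outward from ring D.
- Forward sequence: 4 is converted into the dialdehyde A4. Aldol condensation gives the bis(chalcone) A5. The key step is a double asymmetric conjugate addition of the boronic acid A6 under [RhCl(C2H4)2]2 and a chiral diene, giving the bis(β,β-diaryl ketone) A7. Unmasking and cyclodehydration lead to 10.
- Why the chosen plan is better:
  - The road ends at the same 10 but needs five steps from 4 instead of two.
  - The β-carbon of A5 is deactivated by the trioxygenated ring D and shielded by two ortho benzyloxy groups.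
  - A6 is an electron-rich ortho-oxygenated boronic acid prone to protodeboronation.
  - A second kind of protecting group is required.
  - The chosen plan buys rings A and B and the three carbons of ring C in one commercial flavone.

Key step: step 6

Assumption: the sense of induction of the phosphoric acid on 9 cannot be deduced from structure alone. Both enantiomers of the acid are equally available, and whichever delivers 10 as drawn is meant. Compounds 1 and 5 are taken as commercial.

## Route

Step 1
Reactants: 1 (+)-catechin
Product: 2 (2R,3S)-5,7-bis(benzyloxy)-2-[3,4-bis(benzyloxy)phenyl]chroman-3-ol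
Conditions: BnBr (4.4 equiv), K2CO3, DMF, 0 °C → rt
Reagents that add atoms: benzyl bromide, BrCc1ccccc1
Why: Williamson etherification of the four phenols with a carbonate base that leaves the far less acidic 3-hydroxyl untouched; the mild base and low temperature avoid epimerisation at C2 through a ring E quinone methide, so C2 and C3 of ring F come unchanged from 1.

Step 2
Reactants: 2 (2R,3S)-5,7-bis(benzyloxy)-2-[3,4-bis(benzyloxy)phenyl]chroman-3-ol
Product: 3 (2R,3S)-3,5,7-tris(benzyloxy)-2-[3,4-bis(benzyloxy)phenyl]chroman
Conditions: NaH, BnBr, DMF, 0 °C → rt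
Reagents that add atoms: benzyl bromide, BrCc1ccccc1
Why: Williamson etherification of the secondary alcohol through its sodium alkoxide; with all phenols capped no quinone methide can form, so the strong base is safe, and the ether removes the last acidic hydrogen before the organolithium step.

Step 3
Reactants: 3 (2R,3S)-3,5,7-tris(benzyloxy)-2-[3,4-bis(benzyloxy)phenyl]chroman
Product: 4 (2R,3S)-3,5,7-tris(benzyloxy)-2-[3,4-bis(benzyloxy)phenyl]-6,8-dibromochroman
Conditions: NBS (2.1 equiv), CH2Cl2, 0 °C → rt, dark
Reagents that add atoms: N-bromosuccinimide, O=C1CCC(=O)N1Br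
Why: Electrophilic aromatic bromination; ring D is the only 1,3,5-trioxygenated ring and C6 and C8 are its only free positions, each ortho or para to three oxygens, so two equivalents are consumed there before the dialkoxy ring E reacts.

Step 4
Reactants: 5 3',4',7-trihydroxyflavone
Product: 6 7-(benzyloxy)-2-[3,4-bis(benzyloxy)phenyl]-4H-chromen-4-one
Conditions: BnBr (3.5 equiv), K2CO3, DMF, 60 °C
Reagents that add atoms: benzyl bromide, BrCc1ccccc1
Why: Williamson etherification of three unhindered phenols; the flavone has no 5-hydroxyl, so none is held back by chelation to the carbonyl.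

Step 5
Reactants: 4 (2R,3S)-3,5,7-tris(benzyloxy)-2-[3,4-bis(benzyloxy)phenyl]-6,8-dibromochroman; 6 7-(benzyloxy)-2-[3,4-bis(benzyloxy)phenyl]-4H-chromen-4-one (2.3 equiv)
Product: 8 (2R,3S)-3,5,7-tris(benzyloxy)-2-[3,4-bis(benzyloxy)phenyl]-6,8-bis{7-(benzyloxy)-2-[3,4-bis(benzyloxy)phenyl]-4-hydroxy-4H-chromen-4-yl}chroman (carbinol epimers), via dilithiated catechin ether 7 (not isolated)
Conditions: t-BuLi (4.2 equiv), THF, −78 °C; then 6, THF, −78 → −20 °C; H2O
Reagents that add atoms: tert-butyllithium, [Li]C(C)(C)C (supplies the lithium of 7; none of its atoms stays in 8)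
Why: Irreversible bromine–lithium exchange outruns any attack on benzyl ethers at −78 °C, and each C–Li bond is held between two chelating alkoxy groups; 6 has no enolisable hydrogen and its C2 is blocked by ring B, so the hard aryllithium adds 1,2 to the C4 carbonyl, the classical entry to 4-arylflavylium precursors; the two carbinol centres form without control and are erased in step 6.

Step 6
Reactants: 8 (2R,3S)-3,5,7-tris(benzyloxy)-2-[3,4-bis(benzyloxy)phenyl]-6,8-bis{7-(benzyloxy)-2-[3,4-bis(benzyloxy)phenyl]-4-hydroxy-4H-chromen-4-yl}chroman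
Product: 10 (2R,3S)-3,5,7-tris(benzyloxy)-2-[3,4-bis(benzyloxy)phenyl]-6,8-bis{(4S)-7-(benzyloxy)-2-[3,4-bis(benzyloxy)phenyl]-4H-chromen-4-yl}chroman, via bis(flavylium) dication 9 (not isolated)
Conditions: 3,3'-bis(2,4,6-triisopropylphenyl)-1,1'-binaphthalene-2,2'-diyl hydrogen phosphate (20 mol %, its enantiomer chosen for 4S on both arms of 10), diethyl 2,6-dimethyl-1,4-dihydropyridine-3,5-dicarboxylate (Hantzsch ester, 2.4 equiv), 4 Å molecular sieves, toluene, −20 °C → rt
Reagents that add atoms: none
Why: The phosphoric acid protonates each tertiary, doubly benzylic carbinol and expels water, so rings C and I become aromatic 2,4-diaryl-1-benzopyrylium cations (each arm in turn; drawn doubly ionised as 9) held as contact ion pairs with the chiral phosphate, whose phosphoryl oxygen also binds the N–H of the Hantzsch ester, so hydride is handed to C4 inside the chiral pocket and the acid is returned by the pyridinium formed. The closest known reaction type is the chiral-phosphate-paired 1,4-transfer hydrogenation of 2,4-diaryl-1-benzopyrylium ions generated in situ from chromenols, which gives 4-aryl-4H-chromenes. No ring is closed; two aromatic pyrylium rings are dearomatised. The two new stereocentres, C4 of ring C and C4 of ring I, are both set by the catalyst, because ring D stands perpendicular to each cation and shows it an oxygen substituent on either face (O7 and O1 at C8, O5 and O7 at C6), so the substrate itself has almost no facial bias to oppose the catalyst. The step needs C4 over C2 regioselectivity: the para-benzyloxy group of the coplanar ring B (H) drains charge from C2, the twisted ring D cannot donate to C4, and only the 4H-chromene keeps the aryl enol ether conjugation. That C4 next to a 2,4,6-trioxygenated aryl group is open to a bulky organic hydride donor follows from the known hydride exchange between 4-arylflav-2-enes and flavylium ions. Because 9 is flat, the stereorandom centres and any carbinol isomers of 8 converge on one intermediate. Since ring F labels the molecule, a wrong-face event gives a separable diastereomer and not an enantiomer, and this step fixes the configuration that step 7 relays to all six upper centres.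

Step 7
Reactants: 10 (2R,3S)-3,5,7-tris(benzyloxy)-2-[3,4-bis(benzyloxy)phenyl]-6,8-bis{(4S)-7-(benzyloxy)-2-[3,4-bis(benzyloxy)phenyl]-4H-chromen-4-yl}chroman
Product: 12 (2R,3S)-3,5,7-tris(benzyloxy)-2-[3,4-bis(benzyloxy)phenyl]-6,8-bis{(2R,3S,4S)-7-(benzyloxy)-2-[3,4-bis(benzyloxy)phenyl]-3-hydroxychroman-4-yl}chroman, via bis(3-boryl)flavan 11 (not isolated)
Conditions: BH3·SMe2, THF, 0 °C → rt; then aq NaOH, H2O2, 0 °C
Reagents that add atoms: borane–dimethyl sulfide, C[S+](C)[BH3-] (supplies the boron of 11; only hydrogen stays in 12); hydrogen peroxide, OO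
Why: Hydroboration–oxidation of a cyclic 2-aryl enol ether, as known for flav-2-enes and 1-aryl glycals: O1 polarises C2=C3 so that boron goes to C3 and hydrogen to C2; ring D stands pseudo-axial on the flattened boat to avoid H5 and covers the α face, so borane adds syn from the β face, which makes O3 trans to ring D and, since H2 and boron are cis, trans to the C2 aryl group; oxidation with retention gives (2R,3S,4S) in rings C and I.

Step 8
Reactants: 12 (2R,3S)-3,5,7-tris(benzyloxy)-2-[3,4-bis(benzyloxy)phenyl]-6,8-bis{(2R,3S,4S)-7-(benzyloxy)-2-[3,4-bis(benzyloxy)phenyl]-3-hydroxychroman-4-yl}chroman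
Product: 13 (2R,3S)-2-(3,4-dihydroxyphenyl)-6,8-bis[(2R,3S,4S)-2-(3,4-dihydroxyphenyl)-3,7-dihydroxychroman-4-yl]chroman-3,5,7-triol
Conditions: H2 (1 atm), Pd(OH)2/C, THF–MeOH, rt; filtration and freeze-drying under argon
Reagents that add atoms: none
Why: Hydrogenolysis of benzyl ethers over Pd(OH)2/C is the standard neutral end-game for proanthocyanidins; the ring C2–O1 bonds and the C4 diarylmethine bonds are hindered secondary benzylic bonds that cleave much more slowly, and no stereocentre is touched.

## Compound list

1 | (+)-catechin, (2R,3S) | Oc1cc(O)c2c(c1)O[C@H](c1ccc(O)c(O)c1)[C@@H](O)C2 | starting material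

2 | 5,7,3',4'-tetra-O-benzylcatechin | c9ccccc9COc1cc(OCc9ccccc9)c2c(c1)O[C@H](c1ccc(OCc9ccccc9)c(OCc9ccccc9)c1)[C@@H](O)C2 | intermediate

3 | 3,5,7,3',4'-penta-O-benzylcatechin | c9ccccc9COc1cc(OCc9ccccc9)c2c(c1)O[C@H](c1ccc(OCc9ccccc9)c(OCc9ccccc9)c1)[C@@H](OCc9ccccc9)C2 | intermediate

4 | 6,8-dibromo-penta-O-benzylcatechin | Brc1c(OCc9ccccc9)c2c(c(Br)c1OCc9ccccc9)O[C@H](c1ccc(OCc9ccccc9)c(OCc9ccccc9)c1)[C@@H](OCc9ccccc9)C2 | intermediate

5 | 3',4',7-trihydroxyflavone | O=c1cc(-c2ccc(O)c(O)c2)oc2cc(O)ccc12 | starting material

6 | 3',4',7-tris(benzyloxy)flavone | O=c1cc(-c2ccc(OCc9ccccc9)c(OCc9ccccc9)c2)oc2cc(OCc9ccccc9)ccc12 | intermediate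

7 | 6,8-dilithio-penta-O-benzylcatechin (not isolated) | [Li]c1c(OCc9ccccc9)c2c(c([Li])c1OCc9ccccc9)O[C@H](c1ccc(OCc9ccccc9)c(OCc9ccccc9)c1)[C@@H](OCc9ccccc9)C2 | intermediate

8 | bis(4-hydroxy-4H-chromen-4-yl) adduct, both carbinol carbons undefined | c9ccccc9COc1ccc2c(c1)OC(c1ccc(OCc9ccccc9)c(OCc9ccccc9)c1)=CC2(O)c1c(OCc9ccccc9)c2c(c(C3(O)c4ccc(OCc9ccccc9)cc4OC(c4ccc(OCc9ccccc9)c(OCc9ccccc9)c4)=C3)c1OCc9ccccc9)O[C@H](c1ccc(OCc9ccccc9)c(OCc9ccccc9)c1)[C@@H](OCc9ccccc9)C2 | intermediate

9 | bis(flavylium) dication paired with the chiral phosphate (not isolated) | c9ccccc9COc1ccc2c(c1)[o+]c(-c1ccc(OCc9ccccc9)c(OCc9ccccc9)c1)cc2-c1c(OCc9ccccc9)c2c(c(-c3cc(-c4ccc(OCc9ccccc9)c(OCc9ccccc9)c4)[o+]c4cc(OCc9ccccc9)ccc34)c1OCc9ccccc9)O[C@H](c1ccc(OCc9ccccc9)c(OCc9ccccc9)c1)[C@@H](OCc9ccccc9)C2 | intermediate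

10 | bis[(4S)-4H-chromen-4-yl] compound (bis-flav-2-ene) | c9ccccc9COc1ccc2c(c1)OC(c1ccc(OCc9ccccc9)c(OCc9ccccc9)c1)=C[C@@H]2c1c(OCc9ccccc9)c2c(c([C@@H]3c4ccc(OCc9ccccc9)cc4OC(c4ccc(OCc9ccccc9)c(OCc9ccccc9)c4)=C3)c1OCc9ccccc9)O[C@H](c1ccc(OCc9ccccc9)c(OCc9ccccc9)c1)[C@@H](OCc9ccccc9)C2 | intermediate

11 | bis(3-boryl)flavan, BH2 in the place of each ring C and ring I hydroxyl of 12 (not isolated) | c9ccccc9COc1ccc2c(c1)O[C@H](c1ccc(OCc9ccccc9)c(OCc9ccccc9)c1)[C@@H](B)[C@@H]2c1c(OCc9ccccc9)c2c(c([C@@H]3c4ccc(OCc9ccccc9)cc4O[C@H](c4ccc(OCc9ccccc9)c(OCc9ccccc9)c4)[C@H]3B)c1OCc9ccccc9)O[C@H](c1ccc(OCc9ccccc9)c(OCc9ccccc9)c1)[C@@H](OCc9ccccc9)C2 | intermediate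

12 | undeca-O-benzyl triflavanoid, 3-OH of rings C and I free | c9ccccc9COc1ccc2c(c1)O[C@H](c1ccc(OCc9ccccc9)c(OCc9ccccc9)c1)[C@@H](O)[C@@H]2c1c(OCc9ccccc9)c2c(c([C@@H]3c4ccc(OCc9ccccc9)cc4O[C@H](c4ccc(OCc9ccccc9)c(OCc9ccccc9)c4)[C@H]3O)c1OCc9ccccc9)O[C@H](c1ccc(OCc9ccccc9)c(OCc9ccccc9)c1)[C@@H](OCc9ccccc9)C2 | intermediate

13 | fisetinidol-(4α→8)-[fisetinidol-(4α→6)]-catechin (CNP0289228.3) | Oc1ccc2c(c1)O[C@H](c1ccc(O)c(O)c1)[C@@H](O)[C@@H]2c1c(O)c2c(c([C@@H]3c4ccc(O)cc4O[C@H](c4ccc(O)c(O)c4)[C@H]3O)c1O)O[C@H](c1ccc(O)c(O)c1)[C@@H](O)C2 | target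

## Step count and weak points

Total step count: 8. Longest linear sequence: 7 (steps 1, 2, 3, 5, 6, 7, 8).

**Step 6 (key step).**
- What may go wrong:
  - Facial selectivity may be poor on one or both arms. The 4-aryl group is far larger than in the known cases, and slow rotation about the ring D–C4 axes presents the catalyst with more than one ion-pair geometry.
  - Hydride may be delivered to the more open C2.
  - The enol ether formed may be protonated and reduced further.
- Fallback (sets out from 4, returns at 12): the absolute configuration is moved from the crowded C4 to the open C2 and fixed on a small fragment before the union.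
  - 7-Hydroxychromone is benzylated to 7-(benzyloxy)chromen-4-one F1.
  - Conjugate addition of 3,4-bis(benzyloxy)phenylboronic acid under Pd(OCOCF3)2 and the appropriate enantiomer of the tert-butyl pyridine-oxazoline ligand gives (2S)-7-(benzyloxy)-2-[3,4-bis(benzyloxy)phenyl]chroman-4-one F2.
  - Compound 7, made from 4 as in step 5 and transmetallated with CeCl3 to suppress enolisation, is added to F2 to give the bis(tertiary carbinol) F3.
  - Non-acidic dehydration with methyl N-(triethylammoniosulfonyl)carbamate gives the bis[(2S)-flav-3-ene] F4.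
  - Hydroboration–oxidation as in step 7 puts boron on C3 anti to the C2 aryl group and hydrogen on C4 from the same face. This is again the all-trans array and gives 12.

**Step 5.**
- What may go wrong:
  - The second bromine–lithium exchange may be incomplete.
  - A proton may transfer from a benzylic OCH2 to the aryl anion.
  - The second addition may stall next to the first bulky alkoxide.
- Fallback (sets out from 3 and 6, returns at 9), with no organometallic:
  - Compound 6 is reduced with LiAlH4 and the allylic alcohol ionised with HBF4·OEt2 to 7-(benzyloxy)-2-[3,4-bis(benzyloxy)phenyl]chromenylium tetrafluoroborate F5.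
  - Ring D of 3, a 1,3,5-trialkoxybenzene, attacks C4 of two equivalents of F5 (Friedel–Crafts addition to a flavylium ion, with 2,6-di-tert-butylpyridine as proton sink). This gives the bis(flav-2-ene) as a mixture of C4 epimers F6.
  - Hydride abstraction with trityl tetrafluoroborate erases these centres and gives the bis(flavylium) bis(tetrafluoroborate) F7.
  - Aqueous NaHCO3 converts F7 into the bis(2H-chromen-2-ol) pseudobase F8, which ionises to the same 9 under the conditions of step 6.

**Step 7.**
- What may go wrong:
  - The C3 boron and the ring aryloxide on C2 are antiperiplanar in 11 and may eliminate, with ring opening.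
  - Addition to the crowded trisubstituted alkene may be slow.
- Fallback (sets out from 10, returns at 12):
  - Catalytic OsO4 with N-methylmorpholine N-oxide dihydroxylates C2=C3 from the face opposite ring D to give the bis(2,3-dihydroxy) hemiketal F9.
  - Et3SiH and BF3·OEt2 at low temperature then ionise the hemiketal carbon. Hydride is delivered axially to the 2-aryl oxocarbenium ion, as in the reduction of aryl lactols to C-aryl glycosides. This leaves the C2 aryl group equatorial and trans to O3.

**Step 8.**
- What may go wrong: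
  - Hydrogenolysis may stall as the partly deprotected material changes solubility and adsorbs on the catalyst.
  - A ring C2–O1 bond may slowly cleave on long exposure.
  - The free polyphenol may oxidise in air during isolation.
- Fallback (sets out from 12, returns at 13): non-reductive debenzylation with BCl3 and pentamethylbenzene as benzyl cation scavenger in CH2Cl2 at −78 °C, followed by methanol quench. The 5-deoxy interflavanyl bonds are the acid-resistant type. This makes no new compound (F0).

## Further compounds

F1 | step 6 | 7-(benzyloxy)chromen-4-one | O=c1ccoc2cc(OCc9ccccc9)ccc12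

F2 | step 6 | (2S)-7-(benzyloxy)-2-[3,4-bis(benzyloxy)phenyl]chroman-4-one | c9ccccc9COc1ccc2c(c1)O[C@H](c1ccc(OCc9ccccc9)c(OCc9ccccc9)c1)CC2=O

F3 | step 6 | bis(tertiary carbinol) from 7 and F2, carbinol carbons undefined | c9ccccc9COc1ccc2c(c1)O[C@H](c1ccc(OCc9ccccc9)c(OCc9ccccc9)c1)CC2(O)c1c(OCc9ccccc9)c2c(c(C3(O)c4ccc(OCc9ccccc9)cc4O[C@H](c4ccc(OCc9ccccc9)c(OCc9ccccc9)c4)C3)c1OCc9ccccc9)O[C@H](c1ccc(OCc9ccccc9)c(OCc9ccccc9)c1)[C@@H](OCc9ccccc9)C2

F4 | step 6 | bis[(2S)-flav-3-en-4-yl] compound | c9ccccc9COc1ccc2c(c1)O[C@H](c1ccc(OCc9ccccc9)c(OCc9ccccc9)c1)C=C2c1c(OCc9ccccc9)c2c(c(C3=C[C@@H](c4ccc(OCc9ccccc9)c(OCc9ccccc9)c4)Oc4cc(OCc9ccccc9)ccc34)c1OCc9ccccc9)O[C@H](c1ccc(OCc9ccccc9)c(OCc9ccccc9)c1)[C@@H](OCc9ccccc9)C2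

F5 | step 5 | 7-(benzyloxy)-2-[3,4-bis(benzyloxy)phenyl]chromenylium tetrafluoroborate | c9ccccc9COc1ccc2ccc(-c3ccc(OCc9ccccc9)c(OCc9ccccc9)c3)[o+]c2c1.F[B-](F)(F)F

F6 | step 5 | bis(flav-2-ene), mixture of C4 epimers | c9ccccc9COc1ccc2c(c1)OC(c1ccc(OCc9ccccc9)c(OCc9ccccc9)c1)=CC2c1c(OCc9ccccc9)c2c(c(C3c4ccc(OCc9ccccc9)cc4OC(c4ccc(OCc9ccccc9)c(OCc9ccccc9)c4)=C3)c1OCc9ccccc9)O[C@H](c1ccc(OCc9ccccc9)c(OCc9ccccc9)c1)[C@@H](OCc9ccccc9)C2

F7 | step 5 | bis(flavylium) bis(tetrafluoroborate) | c9ccccc9COc1ccc2c(c1)[o+]c(-c1ccc(OCc9ccccc9)c(OCc9ccccc9)c1)cc2-c1c(OCc9ccccc9)c2c(c(-c3cc(-c4ccc(OCc9ccccc9)c(OCc9ccccc9)c4)[o+]c4cc(OCc9ccccc9)ccc34)c1OCc9ccccc9)O[C@H](c1ccc(OCc9ccccc9)c(OCc9ccccc9)c1)[C@@H](OCc9ccccc9)C2.F[B-](F)(F)F.F[B-](F)(F)F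

F8 | step 5 | bis(2-hydroxy-2H-chromen-4-yl) pseudobase, hemiketal carbons undefined | c9ccccc9COc1ccc2c(c1)OC(O)(c1ccc(OCc9ccccc9)c(OCc9ccccc9)c1)C=C2c1c(OCc9ccccc9)c2c(c(C3=CC(O)(c4ccc(OCc9ccccc9)c(OCc9ccccc9)c4)Oc4cc(OCc9ccccc9)ccc34)c1OCc9ccccc9)O[C@H](c1ccc(OCc9ccccc9)c(OCc9ccccc9)c1)[C@@H](OCc9ccccc9)C2

F9 | step 7 | bis(2,3-dihydroxy) hemiketal, both hydroxyls of each ring on the face opposite ring D | c9ccccc9COc1ccc2c(c1)O[C@](O)(c1ccc(OCc9ccccc9)c(OCc9ccccc9)c1)[C@@H](O)[C@@H]2c1c(OCc9ccccc9)c2c(c([C@@H]3c4ccc(OCc9ccccc9)cc4O[C@](O)(c4ccc(OCc9ccccc9)c(OCc9ccccc9)c4)[C@H]3O)c1OCc9ccccc9)O[C@H](c1ccc(OCc9ccccc9)c(OCc9ccccc9)c1)[C@@H](OCc9ccccc9)C2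

F0 | step 8 | none | none

A1 | alternative 1 | (+)-mollisacacidin, (2R,3S,4R)-2-(3,4-dihydroxyphenyl)chroman-3,4,7-triol | Oc1ccc2c(c1)O[C@H](c1ccc(O)c(O)c1)[C@@H](O)[C@@H]2O

A2 | alternative 2 | (2R,3R)-3,7,3',4'-tetra-O-benzylfustin | c9ccccc9COc1ccc2c(c1)O[C@H](c1ccc(OCc9ccccc9)c(OCc9ccccc9)c1)[C@@H](OCc9ccccc9)C2=O

A3 | alternative 2 | bis(tertiary carbinol) from 7 and A2, carbinol carbons undefined | c9ccccc9COc1ccc2c(c1)O[C@H](c1ccc(OCc9ccccc9)c(OCc9ccccc9)c1)[C@@H](OCc9ccccc9)C2(O)c1c(OCc9ccccc9)c2c(c(C3(O)c4ccc(OCc9ccccc9)cc4O[C@H](c4ccc(OCc9ccccc9)c(OCc9ccccc9)c4)[C@H]3OCc9ccccc9)c1OCc9ccccc9)O[C@H](c1ccc(OCc9ccccc9)c(OCc9ccccc9)c1)[C@@H](OCc9ccccc9)C2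

A4 | alternative 3 | penta-O-benzylcatechin-6,8-dicarbaldehyde | O=Cc1c(OCc9ccccc9)c2c(c(C=O)c1OCc9ccccc9)O[C@H](c1ccc(OCc9ccccc9)c(OCc9ccccc9)c1)[C@@H](OCc9ccccc9)C2

A5 | alternative 3 | 6,8-bis[(E)-3-(3,4-dibenzyloxyphenyl)-3-oxoprop-1-enyl] bis(chalcone) | O=C(c1ccc(OCc9ccccc9)c(OCc9ccccc9)c1)/C=C/c1c(OCc9ccccc9)c2c(c(/C=C/C(=O)c3ccc(OCc9ccccc9)c(OCc9ccccc9)c3)c1OCc9ccccc9)O[C@H](c1ccc(OCc9ccccc9)c(OCc9ccccc9)c1)[C@@H](OCc9ccccc9)C2

A6 | alternative 3 | [4-(benzyloxy)-2-(methoxymethoxy)phenyl]boronic acid | OB(O)c1ccc(OCc9ccccc9)cc1OCOC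

A7 | alternative 3 | bis(β,β-diaryl ketone) with the C4 configuration of 10 | O=C(c1ccc(OCc9ccccc9)c(OCc9ccccc9)c1)C[C@@H](c1ccc(OCc9ccccc9)cc1OCOC)c1c(OCc9ccccc9)c2c(c([C@@H](CC(=O)c3ccc(OCc9ccccc9)c(OCc9ccccc9)c3)c3ccc(OCc9ccccc9)cc3OCOC)c1OCc9ccccc9)O[C@H](c1ccc(OCc9ccccc9)c(OCc9ccccc9)c1)[C@@H](OCc9ccccc9)C2
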